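**Plan**

- Retrosynthesis: the MOM ether on the C2' oxygen is removed last. Ring A is then opened at C1–C2 and C5–C6 (Diels–Alder reaction and aromatisation), which leaves a terminal ynone carrying the complete ring B and a 1,1,3-trioxygenated butadiene.
- The ynone is cut at the carbinol–ethynyl bond (ethynyl Grignard), at the aryl–CH2 bond (aryllithium plus oxirane) and at the aryl–prenyl bond (aryllithium plus prenyl bromide), back to 3,5-dimethoxyphenol.
- Forward: ring B is bought. The prenyl group is placed between the two methoxy groups, the two-carbon arm next to the MOM ether, then the ynone is made. Ring A is the only ring formed and closes in the penultimate step.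
- Enabling feature: ring A has the acyl group on C1, OH on C2 and C4, and H on C3, C5 and C6. Diene carbons C1–C4 (O,O / H / O / H2) and the two alkyne carbons of a terminal ynone (C–acyl and C–H) assemble exactly this pattern, so the acid-labile prenylated ring B never meets a Friedel–Crafts acid.
- Stereochemistry: the target has no stereocentre and no E/Z element. The carbinol carbon of the propargylic alcohol and the ketal carbon of the cycloadduct form racemic and are erased by oxidation and aromatisation.

Key step: step 11

Remark: ring A is numbered from the acyl-bearing carbon (C1), ring B from the CH2-bearing carbon (C1', hydroxyl on C2'). Prenyl means 3-methylbut-2-enyl. The diene is taken as an E/Z mixture at the ketene acetal, which has no consequence after aromatisation.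

**Route**

Step 1
Reactants: 1 3,5-dimethoxyphenol
Product: 2 (3,5-dimethoxyphenoxy)tri(propan-2-yl)silane
Conditions: i-Pr3SiCl, imidazole, DMF, 25 °C
Reagents that add atoms: chlorotri(propan-2-yl)silane, CC(C)[Si](Cl)(C(C)C)C(C)C
Why: Imidazole-promoted O-silylation of a phenol (silyl ether formation) should be clean, and the bulky, weakly coordinating triisopropylsilyloxy group is chosen because it shields its own ortho positions in the next step.

Step 2
Reactants: 2 (3,5-dimethoxyphenoxy)tri(propan-2-yl)silane; 3 prenyl bromide (1-bromo-3-methylbut-2-ene)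
Product: 5 [3,5-dimethoxy-4-(3-methylbut-2-enyl)phenoxy]tri(propan-2-yl)silane, via aryllithium 4 (not isolated)
Conditions: n-BuLi, THF, 0 → 25 °C; then 3, −78 → 25 °C
Reagents that add atoms: none
Why: Directed ortho-metalation should occur at C4, the only site flanked by two methoxy groups and remote from the shielding silyloxy group, and the aryllithium should then displace bromide at the unsubstituted end of the primary allylic bromide (SN2 allylation).

Step 3
Reactants: 5 [3,5-dimethoxy-4-(3-methylbut-2-enyl)phenoxy]tri(propan-2-yl)silane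
Product: 6 3,5-dimethoxy-4-(3-methylbut-2-enyl)phenol
Conditions: Bu4NF, AcOH, THF, 0 → 25 °C
Reagents that add atoms: none
Why: Fluoride-induced cleavage of an aryl silyl ether (desilylation), buffered with acetic acid, should release the symmetric phenol without exposing the electron-rich phenoxide to a basic medium.

Step 4
Reactants: 6 3,5-dimethoxy-4-(3-methylbut-2-enyl)phenol
Product: 7 1,3-dimethoxy-5-(methoxymethoxy)-2-(3-methylbut-2-enyl)benzene
Conditions: MOMCl, i-Pr2NEt, CH2Cl2, 0 → 25 °C
Reagents that add atoms: chloromethyl methyl ether, COCCl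
Why: O-Alkylation of the phenol with chloromethyl methyl ether under amine base (Williamson-type ether formation) installs the group that protects the C2' oxygen and also directs the next lithiation.

Step 5
Reactants: 7 1,3-dimethoxy-5-(methoxymethoxy)-2-(3-methylbut-2-enyl)benzene; 8 oxirane
Product: 10 2-[2,4-dimethoxy-6-(methoxymethoxy)-3-(3-methylbut-2-enyl)phenyl]ethanol, via aryllithium 9 (not isolated)
Conditions: n-BuLi, THF, 0 °C; then 8 (excess), −78 → 25 °C; then H2O
Reagents that add atoms: none
Why: Directed ortho-metalation should take place at one of the two equivalent ring C–H positions, each flanked by the MOM ether and a methoxy group, and the aryllithium then opens oxirane at carbon (epoxide ring opening) to give the 2-arylethanol.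

Step 6
Reactants: 10 2-[2,4-dimethoxy-6-(methoxymethoxy)-3-(3-methylbut-2-enyl)phenyl]ethanol
Product: 11 2-[2,4-dimethoxy-6-(methoxymethoxy)-3-(3-methylbut-2-enyl)phenyl]acetaldehyde
Conditions: Dess–Martin periodinane, CH2Cl2, 0 → 25 °C
Reagents that add atoms: none
Why: Dess–Martin oxidation of a primary alcohol stops at the aldehyde under anhydrous, near-neutral conditions that should leave the trisubstituted alkene and the MOM acetal untouched.

Step 7
Reactants: 11 2-[2,4-dimethoxy-6-(methoxymethoxy)-3-(3-methylbut-2-enyl)phenyl]acetaldehyde; 12 ethynylmagnesium bromide (HC≡CMgBr)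
Product: 13 (±)-1-[2,4-dimethoxy-6-(methoxymethoxy)-3-(3-methylbut-2-enyl)phenyl]but-3-yn-2-ol
Conditions: 12 (0.5 M in THF), THF, −78 → 0 °C; then H2O
Reagents that add atoms: none
Why: 1,2-Addition of the weakly basic alkynyl Grignard reagent to the aldehyde (Grignard addition) should give the secondary propargylic alcohol; its carbinol centre forms without control as a racemate and is removed in step 8.

Step 8
Reactants: 13 (±)-1-[2,4-dimethoxy-6-(methoxymethoxy)-3-(3-methylbut-2-enyl)phenyl]but-3-yn-2-ol
Product: 14 1-[2,4-dimethoxy-6-(methoxymethoxy)-3-(3-methylbut-2-enyl)phenyl]but-3-yn-2-one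
Conditions: Dess–Martin periodinane, CH2Cl2, 0 °C
Reagents that add atoms: none
Why: Dess–Martin oxidation of a secondary propargylic alcohol is a standard entry to terminal ynones and avoids base, which would promote conjugate addition to the product.

Step 9
Reactants: 15 methyl acetoacetate
Product: 16 methyl 3-(trimethylsilyloxy)but-2-enoate (E/Z mixture)
Conditions: Me3SiCl, Et3N, hexane, 25 °C
Reagents that add atoms: chlorotrimethylsilane, C[Si](C)(C)Cl
Why: O-Silylation of the enol form of a β-keto ester with Me3SiCl and Et3N (silyl enol ether formation) is the standard first stage in the preparation of this diene.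

Step 10
Reactants: 16 methyl 3-(trimethylsilyloxy)but-2-enoate
Product: 18 1-methoxy-1,3-bis(trimethylsilyloxy)buta-1,3-diene, via lithium dienolate 17 (not isolated)
Conditions: LiN(i-Pr)2 (LDA, commercial solution), THF, −78 °C; then Me3SiCl, −78 → 0 °C; non-aqueous work-up, distillation
Reagents that add atoms: chlorotrimethylsilane, C[Si](C)(C)Cl
Why: Kinetic γ-deprotonation of the silyloxy crotonate gives the extended (vinylogous) ester enolate, which is silylated on oxygen to the silyl ketene acetal diene (Chan-type diene synthesis).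

Step 11
Reactants: 14 1-[2,4-dimethoxy-6-(methoxymethoxy)-3-(3-methylbut-2-enyl)phenyl]but-3-yn-2-one; 18 1-methoxy-1,3-bis(trimethylsilyloxy)buta-1,3-diene
Product: 20 1-(2,4-dihydroxyphenyl)-2-[2,4-dimethoxy-6-(methoxymethoxy)-3-(3-methylbut-2-enyl)phenyl]ethanone, via cycloadduct 19 (not isolated)
Conditions: 18 (2.5 equiv), toluene, 25 → 60 °C; then 0.5 M aq HCl, THF, 0 °C, 15 min
Reagents that add atoms: none
Why: The electron-rich diene 18 and the electron-poor ynone 14 should combine in a thermal, strongly asynchronous [4+2] cycloaddition in which the diene CH2 terminus bonds to the unsubstituted β-carbon of the ynone (C5–C6 of ring A) and the ketene acetal carbon to the α-carbon (C1–C2), giving cyclohexa-1,4-diene 19; brief dilute acid then hydrolyses both silyl ethers, the mixed ketal expels methanol and the resulting cyclohexenedione tautomerises to the resorcinol. The closest known reaction type is the Diels–Alder reaction of 1,1,3-trioxygenated butadienes with acetylenic ketones and esters, which gives resorcinol derivatives after aromatisation. Ring A closes in an intermolecular six-membered [4+2] mode, equivalent to a Michael addition followed by 6-(enolendo)-exo-trig attack of the allenolate on the oxocarbenium carbon if the two bonds form in sequence. The only new stereocentre, the ketal carbon of 19, forms racemic without control and disappears on aromatisation, so no stereocontrol is needed. The step needs regiocontrol, secured by pairing the largest HOMO coefficient of 18 (the CH2 terminus, raised by the C3 silyloxy group and the ketene acetal) with the largest LUMO coefficient of 14 (the terminal β-carbon), so the oxygens land on C2 and C4 and not on C3 and C5. It also needs chemoselectivity, which the neutral conditions provide: the unactivated prenyl alkene is no dienophile, and the MOM acetal and the enolisable benzylic CH2 are left alone.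

Step 12
Reactants: 20 1-(2,4-dihydroxyphenyl)-2-[2,4-dimethoxy-6-(methoxymethoxy)-3-(3-methylbut-2-enyl)phenyl]ethanone
Product: 21 licoriphenone, 1-(2,4-dihydroxyphenyl)-2-[6-hydroxy-2,4-dimethoxy-3-(3-methylbut-2-enyl)phenyl]ethanone
Conditions: HCl (ca. 0.3 M), MeOH, 0 → 25 °C, stopped at full conversion
Reagents that add atoms: none
Why: Acid-catalysed acetal exchange with methanol (MOM ether cleavage) should free the C2' phenol as dimethoxymethane; low acid strength, low temperature and the poor electrophilicity of the hydrogen-bonded 2,4-dihydroxyphenyl ketone should keep the reaction short of cyclodehydration to the 2-arylbenzofuran.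

**Compound list**

1 | 3,5-dimethoxyphenol | COc1cc(O)cc(OC)c1 | starting material
2 | (3,5-dimethoxyphenoxy)tri(propan-2-yl)silane | COc1cc(O[Si](C(C)C)(C(C)C)C(C)C)cc(OC)c1 | intermediate
3 | prenyl bromide (1-bromo-3-methylbut-2-ene) | CC(C)=CCBr | starting material
4 | [2,6-dimethoxy-4-(triisopropylsilyloxy)phenyl]lithium (formed in the flask) | COc1cc(O[Si](C(C)C)(C(C)C)C(C)C)cc(OC)c1[Li] | intermediate
5 | [3,5-dimethoxy-4-(3-methylbut-2-enyl)phenoxy]tri(propan-2-yl)silane | COc1cc(O[Si](C(C)C)(C(C)C)C(C)C)cc(OC)c1CC=C(C)C | intermediate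
6 | 3,5-dimethoxy-4-(3-methylbut-2-enyl)phenol | COc1cc(O)cc(OC)c1CC=C(C)C | intermediate
7 | 1,3-dimethoxy-5-(methoxymethoxy)-2-(3-methylbut-2-enyl)benzene | COCOc1cc(OC)c(CC=C(C)C)c(OC)c1 | intermediate
8 | oxirane | C1CO1 | starting material
9 | [2,4-dimethoxy-6-(methoxymethoxy)-3-(3-methylbut-2-enyl)phenyl]lithium (formed in the flask) | COCOc1cc(OC)c(CC=C(C)C)c(OC)c1[Li] | intermediate
10 | 2-[2,4-dimethoxy-6-(methoxymethoxy)-3-(3-methylbut-2-enyl)phenyl]ethanol | OCCc1c(OCOC)cc(OC)c(CC=C(C)C)c1OC | intermediate
11 | 2-[2,4-dimethoxy-6-(methoxymethoxy)-3-(3-methylbut-2-enyl)phenyl]acetaldehyde | O=CCc1c(OCOC)cc(OC)c(CC=C(C)C)c1OC | intermediate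
12 | ethynylmagnesium bromide | C#C[Mg]Br | starting material
13 | (±)-1-[2,4-dimethoxy-6-(methoxymethoxy)-3-(3-methylbut-2-enyl)phenyl]but-3-yn-2-ol (racemic) | C#CC(O)Cc1c(OCOC)cc(OC)c(CC=C(C)C)c1OC | intermediate
14 | 1-[2,4-dimethoxy-6-(methoxymethoxy)-3-(3-methylbut-2-enyl)phenyl]but-3-yn-2-one | C#CC(=O)Cc1c(OCOC)cc(OC)c(CC=C(C)C)c1OC | intermediate
15 | methyl acetoacetate | CC(=O)CC(=O)OC | starting material
16 | methyl 3-(trimethylsilyloxy)but-2-enoate (E/Z mixture) | COC(=O)C=C(C)O[Si](C)(C)C | intermediate
17 | lithium 1-methoxy-3-(trimethylsilyloxy)buta-1,3-dien-1-olate (formed in the flask) | COC(O[Li])=CC(=C)O[Si](C)(C)C | intermediate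
18 | 1-methoxy-1,3-bis(trimethylsilyloxy)buta-1,3-diene (E/Z mixture) | COC(=CC(=C)O[Si](C)(C)C)O[Si](C)(C)C | intermediate
19 | (±)-1-[6-methoxy-4,6-bis(trimethylsilyloxy)cyclohexa-1,4-dien-1-yl]-2-[2,4-dimethoxy-6-(methoxymethoxy)-3-(3-methylbut-2-enyl)phenyl]ethanone (racemic, formed in the flask) | COC1(O[Si](C)(C)C)C=C(O[Si](C)(C)C)CC=C1C(=O)Cc1c(OCOC)cc(OC)c(CC=C(C)C)c1OC | intermediate
20 | licoriphenone 2'-O-methoxymethyl ether, 1-(2,4-dihydroxyphenyl)-2-[2,4-dimethoxy-6-(methoxymethoxy)-3-(3-methylbut-2-enyl)phenyl]ethanone | COCOc1cc(OC)c(CC=C(C)C)c(OC)c1CC(=O)c1ccc(O)cc1O | intermediate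
21 | licoriphenone, 1-(2,4-dihydroxyphenyl)-2-[6-hydroxy-2,4-dimethoxy-3-(3-methylbut-2-enyl)phenyl]ethanone | COc1cc(O)c(CC(=O)c2ccc(O)cc2O)c(OC)c1CC=C(C)C | target

**Step count**

Total: 12 steps. Longest linear sequence: 10 steps (steps 1–8, 11, 12); steps 9 and 10 form the two-step diene branch.

**Steps most likely to fail**

Risk 1, step 11 (key step). Three processes could divert the reaction:
- conjugate addition of the diene to the terminal ynone without ring closure, or oligomerisation of the ynone;
- aromatisation by loss of trimethylsilanol instead of methanol, which would leave a methyl ether on C2 of ring A;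
- silyl transfer to the enolisable benzylic ketone.

Fallback, known chemistry that builds the aryl ketone from a preformed resorcinol ring: it sets out from aldehyde 11. 1-Bromo-2,4-bis(methoxymethoxy)benzene F1 (from commercial 4-bromoresorcinol, MOMCl and i-Pr2NEt) would undergo bromine–lithium exchange with n-BuLi in THF at −78 °C to give [2,4-bis(methoxymethoxy)phenyl]lithium F2. Addition of F2 to 11 should give (±)-1-[2,4-bis(methoxymethoxy)phenyl]-2-[2,4-dimethoxy-6-(methoxymethoxy)-3-(3-methylbut-2-enyl)phenyl]ethanol F3. Dess–Martin oxidation would then give 1-[2,4-bis(methoxymethoxy)phenyl]-2-[2,4-dimethoxy-6-(methoxymethoxy)-3-(3-methylbut-2-enyl)phenyl]ethanone F4. Removal of the three MOM groups under the conditions of step 12 brings the sequence back to the route at 21.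

Risk 2, step 12. The liberated C2' hydroxyl could add to the ketone under acid and lose water (cyclodehydration to a 2-arylbenzofuran), and HCl or methanol could add across the prenyl alkene if the reaction is pushed.

Fallback, exchange of the acid-labile group for one removed under neutral conditions before the ketone exists: it sets out from 13.
- HCl in MeOH at 25 °C should cleave the MOM ether at a stage with no carbonyl group, giving 2-(2-hydroxybut-3-ynyl)-3,5-dimethoxy-4-(3-methylbut-2-enyl)phenol F5.
- Allyl bromide and K2CO3 in acetone should alkylate the phenol selectively to 1-[2,4-dimethoxy-3-(3-methylbut-2-enyl)-6-(prop-2-enyloxy)phenyl]but-3-yn-2-ol F6.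
- Dess–Martin oxidation gives 1-[2,4-dimethoxy-3-(3-methylbut-2-enyl)-6-(prop-2-enyloxy)phenyl]but-3-yn-2-one F7.
- Diels–Alder reaction with 18 under the conditions of step 11 gives, through the allyl-protected cycloadduct F8, licoriphenone 2'-O-allyl ether F9.
- Deallylation with catalytic Pd(PPh3)4 and morpholine in THF at 25 °C returns to the route at 21 without any acid.

Risk 3, step 5. Opening of oxirane by the hindered, chelated aryllithium may be slow. The anion would then merely be protonated on work-up, or would equilibrate on warming to the benzylic and allylic CH2 of the prenyl group.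

Fallback, one-carbon homologation of a benzaldehyde in place of the epoxide opening: it sets out from 7.
- Lithiation as in step 5 and trapping of 9 with DMF at −78 °C should give 2,4-dimethoxy-6-(methoxymethoxy)-3-(3-methylbut-2-enyl)benzaldehyde F10.
- Wittig reaction with Ph3P=CHOMe (from [Ph3PCH2OMe]Cl and KOt-Bu in THF, 0 °C) gives the enol ether 1,5-dimethoxy-2-(2-methoxyethenyl)-3-(methoxymethoxy)-4-(3-methylbut-2-enyl)benzene F11 as an E/Z mixture.
- Brief hydrolysis of F11 with dilute aqueous acid in THF at 0–25 °C, under which an enol ether reacts far faster than an aryl MOM ether, returns to the route at 11.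

**Further compounds**

F1 | step 11 | 1-bromo-2,4-bis(methoxymethoxy)benzene | COCOc1ccc(Br)c(OCOC)c1
F2 | step 11 | [2,4-bis(methoxymethoxy)phenyl]lithium | [Li]c1ccc(OCOC)cc1OCOC
F3 | step 11 | (±)-1-[2,4-bis(methoxymethoxy)phenyl]-2-[2,4-dimethoxy-6-(methoxymethoxy)-3-(3-methylbut-2-enyl)phenyl]ethanol (racemic) | COCOc1ccc(C(O)Cc2c(OCOC)cc(OC)c(CC=C(C)C)c2OC)c(OCOC)c1
F4 | step 11 | 1-[2,4-bis(methoxymethoxy)phenyl]-2-[2,4-dimethoxy-6-(methoxymethoxy)-3-(3-methylbut-2-enyl)phenyl]ethanone | COCOc1ccc(C(=O)Cc2c(OCOC)cc(OC)c(CC=C(C)C)c2OC)c(OCOC)c1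
F5 | step 12 | (±)-2-(2-hydroxybut-3-ynyl)-3,5-dimethoxy-4-(3-methylbut-2-enyl)phenol (racemic) | C#CC(O)Cc1c(O)cc(OC)c(CC=C(C)C)c1OC
F6 | step 12 | (±)-1-[2,4-dimethoxy-3-(3-methylbut-2-enyl)-6-(prop-2-enyloxy)phenyl]but-3-yn-2-ol (racemic) | C#CC(O)Cc1c(OCC=C)cc(OC)c(CC=C(C)C)c1OC
F7 | step 12 | 1-[2,4-dimethoxy-3-(3-methylbut-2-enyl)-6-(prop-2-enyloxy)phenyl]but-3-yn-2-one | C#CC(=O)Cc1c(OCC=C)cc(OC)c(CC=C(C)C)c1OC
F8 | step 12 | (±)-1-[6-methoxy-4,6-bis(trimethylsilyloxy)cyclohexa-1,4-dien-1-yl]-2-[2,4-dimethoxy-3-(3-methylbut-2-enyl)-6-(prop-2-enyloxy)phenyl]ethanone (racemic, formed in the flask) | COC1(O[Si](C)(C)C)C=C(O[Si](C)(C)C)CC=C1C(=O)Cc1c(OCC=C)cc(OC)c(CC=C(C)C)c1OC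
F9 | step 12 | licoriphenone 2'-O-allyl ether, 1-(2,4-dihydroxyphenyl)-2-[2,4-dimethoxy-3-(3-methylbut-2-enyl)-6-(prop-2-enyloxy)phenyl]ethanone | C=CCOc1cc(OC)c(CC=C(C)C)c(OC)c1CC(=O)c1ccc(O)cc1O
F10 | step 5 | 2,4-dimethoxy-6-(methoxymethoxy)-3-(3-methylbut-2-enyl)benzaldehyde | O=Cc1c(OCOC)cc(OC)c(CC=C(C)C)c1OC
F11 | step 5 | 1,5-dimethoxy-2-(2-methoxyethenyl)-3-(methoxymethoxy)-4-(3-methylbut-2-enyl)benzene (E/Z mixture) | COC=Cc1c(OCOC)cc(OC)c(CC=C(C)C)c1OC
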